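Product in the epsilon and theta runs climbs on one common course within the scatter, reaching 44.3% and 43.5% at 10.0 h, although c_partner differs 7.06 times between them. Read from those readings, product forms on average at 0.439 mM h⁻¹ up to 10.0 h.

common to all: substrate 10 mM; free catalyst 20 µM

|  | partner | remark | time |
|---|---|---|---|
| epsilon | 17 mM | run made earlier |  |
| theta | 120 mM | run made earlier |  |
| alder | 12.0 mM |  | 15 h |
| birch | 25.0 mM |  | 15 h |
| ash | 50.0 mM |  | 15 h |
| larch | 100 mM |  | 15 h |

| run | time / h | product / % |
|---|---|---|
| epsilon | 0.833 | 3.1 |
| epsilon | 2.00 | 11.5 |
| epsilon | 5.00 | 23.0 |
| epsilon | 10.0 | 44.3 |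
| theta | 2.50 | 13.4 |
| theta | 5.00 | 22.4 |
| theta | 8.00 | 34.7 |
| theta | 10.0 | 43.5 |

(standard deviation of a reading: 1 percentage point)

- [product] at the end for alder, birch, ash, larch, in this order
- the course of these numbers from the first flask to the last (rises, then falls / hardly changes / falls all the way / rises all the way / falls, then rises)

- what was read earlier has a scatter of 1 percentage point, one standard deviation
- "hardly changes" means that all values lie within two and a half points (for a concentration: within two and a half percent of the largest)

Since the two runs show c_partner making no visible difference, the row can be expected to part if partner runs short during a flask. Two times therefore matter. The first is the asked 15 h. The second is the partner reserve time, the starting c_partner divided by the read rate of product, assuming one partner is spent per product: 27.3 h for alder. Alder has the smallest charge and so the shortest reserve, yet its reserve is 1.82 times the asked time; birch has 56.9 h. On the same assumption substrate is the limiting reagent, its charge being smaller than each charge of partner. This reckoning expects a level row and sets no height for it.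

The forecast gives 6.4 mM in each flask, with the course hardly changes, on the ground that “The reaction is therefore zero order in partner over this range”.

The flasks give 5.92 mM, 5.94 mM, 5.95 mM and 5.95 mM, so the course is hardly changes, as forecast.

    catalyst intermediate A ⇌ by-product + catalyst intermediate B (K = 0.0240 M, k = 0.0430 s⁻¹)
    substrate + catalyst intermediate B ⇌ catalyst intermediate C (K = 55.0 L mol⁻¹, k = 6.90 L mol⁻¹ s⁻¹)
    partner + free catalyst → catalyst intermediate A (k = 81.0 L mol⁻¹ s⁻¹)
    catalyst intermediate D ⇌ free catalyst + product (K = 0.0120 M, k = 0.0430 s⁻¹)
    catalyst intermediate C → catalyst intermediate D (k = 0.0380 s⁻¹)

The forecast fails if a run shows the course of the one-step fit first order in substrate, partner and free catalyst: rises all the way. In alder, the half-life of partner by its capture on free catalyst stands at 16 h after 15.0 h, longer than the asked 15 h. At that time 51% of alder's partner remains. Alder, with a reserve time of 27.3 h, has spent 49.0% of its partner by the end, and birch, with 56.9 h, has spent 23.8%.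

(The data were computed for an exercise, noise included.)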